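**Retrosynthetic overview** (elemane numbering: C10 quaternary with Me and vinyl, C5 bearing the C3/C4/C15 isopropenyl unit, C6–O lactone, C7, C8–O ester, C9 methylene, C11/C12/C13 acrylate)
1. Target ⇒ C8 alcohol of the bicyclic lactone + (Z)-2-(silyloxymethyl)but-2-enoic acid; C15–OH comes from a late allylic hydroxylation of the isopropenyl group.
2. Bicyclic lactone ⇒ one acyclic C6 aldehyde carrying a (Z)-2-(borylmethyl)enoate: intramolecular allylboration closes C6–C7 (cyclohexane; C6 and C7 set) and the resulting borate lactonises in the same pot.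
3. Allylboronate ⇒ ynoate (conjugate hydroalumination, borylmethylation); C8 ⇒ asymmetric propiolate addition to a C8 aldehyde; that aldehyde ⇒ terminal alkyne (anti-Markovnikov hydration).
4. C5/C10 ⇒ enantioselective boron Ireland–Claisen rearrangement of (E)-3-methylpent-2-en-4-yn-1-yl 3-methylbut-3-enoate.
5. Ring order: cyclohexane (C–C bond) first, lactone (C–O bond) second, both in step 9.

Assumption: the (R,R)-bromoborane of step 2 and (R,R)-ProPhenol of step 6 are taken to give the configurations written (2S,3S and 4S); if either sense of induction is the opposite, the antipodal controller is used.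

**Step 1**
Reactants: 1 (E)-3-methylpent-2-en-4-yn-1-ol; 2 3-methylbut-3-enoic acid
Product: 3 (E)-3-methylpent-2-en-4-yn-1-yl 3-methylbut-3-enoate
Conditions: DCC, DMAP (5 mol%), CH2Cl2, 0 °C
Reagents that add atoms: none
Why: Steglich esterification at 0 °C with little DMAP joins the two pieces without moving the β,γ double bond of the acid into conjugation, and no stereocentre is formed.

**Step 2**
Reactants: 3 (E)-3-methylpent-2-en-4-yn-1-yl 3-methylbut-3-enoate
Product: 6 (2S,3S)-3-ethynyl-3-methyl-2-(prop-1-en-2-yl)pent-4-enoic acid, via boron ketene acetal 4 (not isolated), via acyloxyborane 5 (not isolated)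
Conditions: (4R,5R)-2-bromo-4,5-diphenyl-1,3-bis[3,5-bis(trifluoromethyl)phenylsulfonyl]-1,3,2-diazaborolidine (1.2 equiv), Et3N, toluene–hexane, −78 °C, then 4 °C, 7 d; aqueous work-up
Reagents that add atoms: none
Why: Enantioselective boron-mediated Ireland–Claisen rearrangement (Corey type), in which soft enolisation is intended to give the ketene acetal with the isopropenyl group trans to O–B, the chair transition state (ethynyl equatorial from the E-alkene, isopropenyl axial) sets C5 and C10 in the elemane relative configuration, and the C2-symmetric sulfonamide ligand on boron selects the enolate face and so the absolute configuration.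

**Step 3**
Reactants: 6 (2S,3S)-3-ethynyl-3-methyl-2-(prop-1-en-2-yl)pent-4-enoic acid
Product: 7 (2S,3S)-3-ethynyl-3-methyl-2-(prop-1-en-2-yl)pent-4-en-1-ol
Conditions: LiAlH4, THF, 0 °C to rt
Reagents that add atoms: none
Why: Hydride reduction of the acid through its carboxylate (which shields the epimerisable α-centre) gives the primary alcohol, while the isolated alkenes and the alkyne are inert.

**Step 4**
Reactants: 7 (2S,3S)-3-ethynyl-3-methyl-2-(prop-1-en-2-yl)pent-4-en-1-ol
Product: 8 triethyl{[(2S,3S)-3-ethynyl-3-methyl-2-(prop-1-en-2-yl)pent-4-en-1-yl]oxy}silane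
Conditions: TESCl, imidazole, CH2Cl2, 0 °C
Reagents that add atoms: chlorotriethylsilane CC[Si](Cl)(CC)CC
Why: Silylation masks the future C6 oxygen as a primary TES ether, which prevents lactol formation with the C8 aldehyde and is later oxidised directly to the aldehyde.

**Step 5**
Reactants: 8 triethyl{[(2S,3S)-3-ethynyl-3-methyl-2-(prop-1-en-2-yl)pent-4-en-1-yl]oxy}silane
Product: 9 (3S,4S)-3-ethenyl-3,5-dimethyl-4-[(triethylsilyloxy)methyl]hex-5-enal
Conditions: CpRu(MeCN)3PF6 (5 mol%), 5,5'-bis(trifluoromethyl)-2,2'-bipyridine (5 mol%), H2O, acetone, 50 °C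
Reagents that add atoms: water O
Why: Ruthenium-vinylidene anti-Markovnikov hydration of the terminal alkyne gives the C8 aldehyde under neutral conditions that leave the alkenes and the TES ether untouched.

**Step 6**
Reactants: 9 (3S,4S)-3-ethenyl-3,5-dimethyl-4-[(triethylsilyloxy)methyl]hex-5-enal; 10 methyl propiolate
Product: 11 methyl (4S,6S,7S)-6-ethenyl-4-hydroxy-6,8-dimethyl-7-[(triethylsilyloxy)methyl]non-8-en-2-ynoate
Conditions: ZnMe2, (R,R)-ProPhenol (20 mol%), Ph3PO (40 mol%), toluene, 4 °C; aq. NH4Cl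
Reagents that add atoms: none
Why: Zinc–ProPhenol asymmetric alkynylation (Trost type) delivers the propiolate-derived alkynylzinc to one aldehyde face under catalyst control, setting C8 as (S), and the minor C8 epimer is a diastereomer that is removed by chromatography.

**Step 7**
Reactants: 11 methyl (4S,6S,7S)-6-ethenyl-4-hydroxy-6,8-dimethyl-7-[(triethylsilyloxy)methyl]non-8-en-2-ynoate
Product: 12 methyl (4S,6S,7S)-6-ethenyl-6,8-dimethyl-4-(triethylsilyloxy)-7-[(triethylsilyloxy)methyl]non-8-en-2-ynoate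
Conditions: TESCl, imidazole, DMAP (cat.), DMF, rt
Reagents that add atoms: chlorotriethylsilane CC[Si](Cl)(CC)CC
Why: Silylation blocks the C8 oxygen so that it can neither close a butenolide onto the cis ester made in step 8 nor compete with the C6 oxygen in the lactonisation of step 9.

**Step 8**
Reactants: 12 methyl (4S,6S,7S)-6-ethenyl-6,8-dimethyl-4-(triethylsilyloxy)-7-[(triethylsilyloxy)methyl]non-8-en-2-ynoate; 13 2-(iodomethyl)-4,4,5,5-tetramethyl-1,3,2-dioxaborolane
Product: 15 methyl (2Z,4S,6S,7S)-6-ethenyl-6,8-dimethyl-2-[(4,4,5,5-tetramethyl-1,3,2-dioxaborolan-2-yl)methyl]-4-(triethylsilyloxy)-7-[(triethylsilyloxy)methyl]nona-2,8-dienoate, via aluminium allenolate 14 (not isolated)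
Conditions: i-Bu2AlH (DIBAL-H), HMPA, THF, 0 °C; then 13, 0 °C to rt
Reagents that add atoms: none
Why: Conjugate hydroalumination of the ynoate gives the aluminium allenolate, which is C-alkylated by the iodomethylboronate (boron ate complex, 1,2-shift) on the side away from the C8 substituent, so that H and CH2Bpin end up cis and C8 ends up cis to the ester, which is the allylboronate geometry that leads to a trans lactone.

**Step 9** (key step)
Reactants: 15 methyl (2Z,4S,6S,7S)-6-ethenyl-6,8-dimethyl-2-[(4,4,5,5-tetramethyl-1,3,2-dioxaborolan-2-yl)methyl]-4-(triethylsilyloxy)-7-[(triethylsilyloxy)methyl]nona-2,8-dienoate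
Product: 18 (3aS,4S,6S,7S,7aR)-6-ethenyl-6-methyl-3-methylidene-7-(prop-1-en-2-yl)-4-(triethylsilyloxy)hexahydro-1-benzofuran-2(3H)-one, via aldehyde 16 (not isolated), via cyclohexyl borate 17 (not isolated)
Conditions: (COCl)2, DMSO, CH2Cl2, −78 to −40 °C; Et3N, −78 °C to rt; then toluene, 60 °C; then PPTS (cat.), 40 °C
Reagents that add atoms: none
Why: Proposed new method: the Swern reagent converts only the primary TES ether into the aldehyde, whose carbonyl is attacked by the tethered 2-(methoxycarbonyl)allylboronate through a chair–chair (trans-decalin-like) Zimmerman–Traxler transition state with C8 trans to the CH2B carbon, the isopropenyl, vinyl and OTES groups equatorial and the C10 methyl axial, so that C6–O and C7–C11 are formed trans-diequatorial, and the borate then closes onto the methyl ester to give the trans-fused α-methylene lactone, forming the cyclohexane and the lactone in one operation; the closest known reactions are the intramolecular allylboration of aldehydes (E-type allylboronate gives the trans-2-alkenylcycloalkanol), the tandem allylboration–lactonisation of 2-alkoxycarbonyl allylboronates and the direct Swern oxidation of primary TES ethers.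

**Step 10**
Reactants: 18 (3aS,4S,6S,7S,7aR)-6-ethenyl-6-methyl-3-methylidene-7-(prop-1-en-2-yl)-4-(triethylsilyloxy)hexahydro-1-benzofuran-2(3H)-one
Product: 19 (3aR,4S,6S,7S,7aR)-6-ethenyl-4-hydroxy-6-methyl-3-methylidene-7-(prop-1-en-2-yl)hexahydro-1-benzofuran-2(3H)-one
Conditions: HF·pyridine, pyridine, THF, 0 °C
Reagents that add atoms: none
Why: Buffered fluoride desilylation removes the only silyl ether without base, so the α-methylene lactone neither adds nucleophiles nor translactonises to the C8 oxygen.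

**Step 11**
Reactants: 20 (E)-but-2-enal
Product: 22 (Z)-2-bromobut-2-enal, via dibromide 21 (not isolated)
Conditions: Br2, CH2Cl2, −20 °C; then Et3N, 0 °C to rt
Reagents that add atoms: bromine BrBr
Why: Bromine addition followed by amine-induced dehydrobromination gives the thermodynamically preferred α-bromo enal with Br cis to the methyl group.

**Step 12**
Reactants: 22 (Z)-2-bromobut-2-enal
Product: 23 (Z)-2-bromobut-2-en-1-ol
Conditions: NaBH4, CeCl3·7H2O, MeOH, 0 °C
Reagents that add atoms: none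
Why: Luche 1,2-reduction gives the allylic alcohol without touching the vinyl bromide or the alkene geometry.

**Step 13**
Reactants: 23 (Z)-2-bromobut-2-en-1-ol
Product: 24 {[(Z)-2-bromobut-2-en-1-yl]oxy}(tert-butyl)dimethylsilane
Conditions: TBSCl, imidazole, DMF, rt
Reagents that add atoms: tert-butyldimethylsilyl chloride CC(C)(C)[Si](C)(C)Cl
Why: Silylation protects the hydroxyl for the lithiation and for the later acylation.

**Step 14**
Reactants: 24 {[(Z)-2-bromobut-2-en-1-yl]oxy}(tert-butyl)dimethylsilane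
Product: 26 (Z)-2-{[(tert-butyldimethylsilyl)oxy]methyl}but-2-enoic acid, via vinyllithium 25 (not isolated)
Conditions: t-BuLi (2.1 equiv), Et2O, −78 °C; CO2; dilute HCl, 0 °C
Reagents that add atoms: carbon dioxide O=C=O
Why: Bromine–lithium exchange and carboxylation both proceed with retention of alkene geometry at −78 °C, so the carboxyl group ends up cis to the methyl group (the sarracinate geometry).

**Step 15**
Reactants: 19 (3aR,4S,6S,7S,7aR)-6-ethenyl-4-hydroxy-6-methyl-3-methylidene-7-(prop-1-en-2-yl)hexahydro-1-benzofuran-2(3H)-one; 26 (Z)-2-{[(tert-butyldimethylsilyl)oxy]methyl}but-2-enoic acid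
Product: 28 (3aR,4S,6S,7S,7aR)-6-ethenyl-6-methyl-3-methylidene-2-oxo-7-(prop-1-en-2-yl)octahydro-1-benzofuran-4-yl (2Z)-2-{[(tert-butyldimethylsilyl)oxy]methyl}but-2-enoate, via mixed anhydride 27 (not isolated)
Conditions: 2,4,6-trichlorobenzoyl chloride, Et3N, toluene, rt; then 19, 70 °C (no DMAP)
Reagents that add atoms: none
Why: Yamaguchi-type mixed-anhydride esterification run without a nucleophilic catalyst acylates the equatorial C8 hydroxyl while avoiding the addition–elimination pathway that isomerises angelate-type (Z) acids to the E isomers.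

**Step 16**
Reactants: 28 (3aR,4S,6S,7S,7aR)-6-ethenyl-6-methyl-3-methylidene-2-oxo-7-(prop-1-en-2-yl)octahydro-1-benzofuran-4-yl (2Z)-2-{[(tert-butyldimethylsilyl)oxy]methyl}but-2-enoate
Product: 29 (3aR,4S,6S,7R,7aR)-6-ethenyl-7-(3-hydroxyprop-1-en-2-yl)-6-methyl-3-methylidene-2-oxooctahydro-1-benzofuran-4-yl (2Z)-2-{[(tert-butyldimethylsilyl)oxy]methyl}but-2-enoate
Conditions: SeO2 (0.3 equiv), t-BuOOH, salicylic acid (cat.), CH2Cl2, rt
Reagents that add atoms: selenium dioxide O=[Se]=O (oxygen carrier); tert-butyl hydroperoxide CC(C)(C)OO (terminal oxidant)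
Why: Selenium dioxide allylic hydroxylation (ene reaction then 2,3-sigmatropic shift) attacks the isopropenyl group, the only electron-rich alkene with allylic hydrogens, at its methyl group in preference to the hindered C5 methine, and the catalytic protocol limits over-oxidation to the enal.

**Step 17**
Reactants: 29 (3aR,4S,6S,7R,7aR)-6-ethenyl-7-(3-hydroxyprop-1-en-2-yl)-6-methyl-3-methylidene-2-oxooctahydro-1-benzofuran-4-yl (2Z)-2-{[(tert-butyldimethylsilyl)oxy]methyl}but-2-enoate
Product: 30 (3aR,4S,6S,7R,7aR)-6-ethenyl-7-(3-hydroxyprop-1-en-2-yl)-6-methyl-3-methylidene-2-oxooctahydro-1-benzofuran-4-yl (2Z)-2-(hydroxymethyl)but-2-enoate (CNP0111202.1)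
Conditions: HF·pyridine, pyridine, THF, 0 °C to rt
Reagents that add atoms: none
Why: Buffered fluoride desilylation frees the primary allylic alcohol without base, so both esters, the Z geometry and the α-methylene lactone survive.

**Compound list**
1 | (E)-3-methylpent-2-en-4-yn-1-ol | OC/C=C(\C)C#C | starting material
2 | 3-methylbut-3-enoic acid | C=C(C)CC(=O)O | starting material
3 | (E)-3-methylpent-2-en-4-yn-1-yl 3-methylbut-3-enoate | C=C(C)CC(=O)OC/C=C(\C)C#C | intermediate
4 | boron ketene acetal of 3 (isopropenyl cis to the allyloxy oxygen and trans to O–B; boron in the (4R,5R)-4,5-diphenyl-1,3-bis[3,5-bis(trifluoromethyl)phenylsulfonyl]-1,3,2-diazaborolidine ring) | C=C(C)/C=C(/OB1N(S(=O)(=O)c2cc(cc(c2)C(F)(F)F)C(F)(F)F)[C@H](c2ccccc2)[C@@H](c2ccccc2)N1S(=O)(=O)c1cc(cc(c1)C(F)(F)F)C(F)(F)F)\OC/C=C(\C)C#C | intermediate (not isolated)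
5 | acyloxyborane of acid 6 with the same diazaborolidine | C=C[C@](C)(C#C)[C@H](C(=C)C)C(=O)OB1N(S(=O)(=O)c2cc(cc(c2)C(F)(F)F)C(F)(F)F)[C@H](c2ccccc2)[C@@H](c2ccccc2)N1S(=O)(=O)c1cc(cc(c1)C(F)(F)F)C(F)(F)F | intermediate (not isolated)
6 | (2S,3S)-3-ethynyl-3-methyl-2-(prop-1-en-2-yl)pent-4-enoic acid | C=C[C@](C)(C#C)[C@H](C(=C)C)C(=O)O | intermediate
7 | (2S,3S)-3-ethynyl-3-methyl-2-(prop-1-en-2-yl)pent-4-en-1-ol | C=C[C@](C)(C#C)[C@H](C(=C)C)CO | intermediate
8 | triethyl{[(2S,3S)-3-ethynyl-3-methyl-2-(prop-1-en-2-yl)pent-4-en-1-yl]oxy}silane | C=C[C@](C)(C#C)[C@H](C(=C)C)CO[Si](CC)(CC)CC | intermediate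
9 | (3S,4S)-3-ethenyl-3,5-dimethyl-4-[(triethylsilyloxy)methyl]hex-5-enal | C=C[C@](C)(CC=O)[C@H](C(=C)C)CO[Si](CC)(CC)CC | intermediate
10 | methyl propiolate | C#CC(=O)OC | starting material
11 | methyl (4S,6S,7S)-6-ethenyl-4-hydroxy-6,8-dimethyl-7-[(triethylsilyloxy)methyl]non-8-en-2-ynoate | C=C[C@](C)(C[C@H](O)C#CC(=O)OC)[C@H](C(=C)C)CO[Si](CC)(CC)CC | intermediate
12 | methyl (4S,6S,7S)-6-ethenyl-6,8-dimethyl-4-(triethylsilyloxy)-7-[(triethylsilyloxy)methyl]non-8-en-2-ynoate | C=C[C@](C)(C[C@H](O[Si](CC)(CC)CC)C#CC(=O)OC)[C@H](C(=C)C)CO[Si](CC)(CC)CC | intermediate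
13 | 2-(iodomethyl)-4,4,5,5-tetramethyl-1,3,2-dioxaborolane | ICB1OC(C)(C)C(C)(C)O1 | starting material
14 | diisobutylaluminium allenolate of 12 (O-bound, C7H=C11=C(OMe)OAl) | C=C[C@](C)(C[C@H](O[Si](CC)(CC)CC)C=C=C(OC)O[Al](CC(C)C)CC(C)C)[C@H](C(=C)C)CO[Si](CC)(CC)CC | intermediate (not isolated)
15 | methyl (2Z,4S,6S,7S)-6-ethenyl-6,8-dimethyl-2-[(4,4,5,5-tetramethyl-1,3,2-dioxaborolan-2-yl)methyl]-4-(triethylsilyloxy)-7-[(triethylsilyloxy)methyl]nona-2,8-dienoate | C=C[C@](C)(C[C@H](O[Si](CC)(CC)CC)/C=C(/CB1OC(C)(C)C(C)(C)O1)C(=O)OC)[C@H](C(=C)C)CO[Si](CC)(CC)CC | intermediate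
16 | methyl (2Z,4S,6S,7S)-6-ethenyl-7-formyl-6,8-dimethyl-2-[(4,4,5,5-tetramethyl-1,3,2-dioxaborolan-2-yl)methyl]-4-(triethylsilyloxy)nona-2,8-dienoate | C=C[C@](C)(C[C@H](O[Si](CC)(CC)CC)/C=C(/CB1OC(C)(C)C(C)(C)O1)C(=O)OC)[C@H](C(=C)C)C=O | intermediate (not isolated)
17 | methyl 2-[(1S,2R,3S,4S,6S)-4-ethenyl-4-methyl-3-(prop-1-en-2-yl)-2-[(4,4,5,5-tetramethyl-1,3,2-dioxaborolan-2-yl)oxy]-6-(triethylsilyloxy)cyclohexyl]prop-2-enoate | C=C[C@]1(C)C[C@H](O[Si](CC)(CC)CC)[C@@H](C(=C)C(=O)OC)[C@H](OB2OC(C)(C)C(C)(C)O2)[C@H]1C(=C)C | intermediate (not isolated)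
18 | (3aS,4S,6S,7S,7aR)-6-ethenyl-6-methyl-3-methylidene-7-(prop-1-en-2-yl)-4-(triethylsilyloxy)hexahydro-1-benzofuran-2(3H)-one | C=C[C@]1(C)C[C@H](O[Si](CC)(CC)CC)[C@H]2C(=C)C(=O)O[C@@H]2[C@H]1C(=C)C | intermediate
19 | (3aR,4S,6S,7S,7aR)-6-ethenyl-4-hydroxy-6-methyl-3-methylidene-7-(prop-1-en-2-yl)hexahydro-1-benzofuran-2(3H)-one | C=C[C@]1(C)C[C@H](O)[C@H]2C(=C)C(=O)O[C@@H]2[C@H]1C(=C)C | intermediate
20 | (E)-but-2-enal (crotonaldehyde) | C/C=C/C=O | starting material
21 | 2,3-dibromobutanal | CC(Br)C(Br)C=O | intermediate (not isolated)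
22 | (Z)-2-bromobut-2-enal | C/C=C(\Br)C=O | intermediate
23 | (Z)-2-bromobut-2-en-1-ol | C/C=C(\Br)CO | intermediate
24 | {[(Z)-2-bromobut-2-en-1-yl]oxy}(tert-butyl)dimethylsilane | C/C=C(\Br)CO[Si](C)(C)C(C)(C)C | intermediate
25 | (E)-1-[(tert-butyldimethylsilyl)oxy]but-2-en-2-yllithium | C/C=C(\[Li])CO[Si](C)(C)C(C)(C)C | intermediate (not isolated)
26 | (Z)-2-{[(tert-butyldimethylsilyl)oxy]methyl}but-2-enoic acid | C/C=C(/CO[Si](C)(C)C(C)(C)C)C(=O)O | intermediate
27 | (Z)-2-{[(tert-butyldimethylsilyl)oxy]methyl}but-2-enoic 2,4,6-trichlorobenzoic anhydride | C/C=C(/CO[Si](C)(C)C(C)(C)C)C(=O)OC(=O)c1c(Cl)cc(Cl)cc1Cl | intermediate (not isolated)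
28 | (3aR,4S,6S,7S,7aR)-6-ethenyl-6-methyl-3-methylidene-2-oxo-7-(prop-1-en-2-yl)octahydro-1-benzofuran-4-yl (2Z)-2-{[(tert-butyldimethylsilyl)oxy]methyl}but-2-enoate | C=C[C@]1(C)C[C@H](OC(=O)/C(=C\C)CO[Si](C)(C)C(C)(C)C)[C@H]2C(=C)C(=O)O[C@@H]2[C@H]1C(=C)C | intermediate
29 | (3aR,4S,6S,7R,7aR)-6-ethenyl-7-(3-hydroxyprop-1-en-2-yl)-6-methyl-3-methylidene-2-oxooctahydro-1-benzofuran-4-yl (2Z)-2-{[(tert-butyldimethylsilyl)oxy]methyl}but-2-enoate | C=C[C@]1(C)C[C@H](OC(=O)/C(=C\C)CO[Si](C)(C)C(C)(C)C)[C@H]2C(=C)C(=O)O[C@@H]2[C@H]1C(=C)CO | intermediate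
30 | (3aR,4S,6S,7R,7aR)-6-ethenyl-7-(3-hydroxyprop-1-en-2-yl)-6-methyl-3-methylidene-2-oxooctahydro-1-benzofuran-4-yl (2Z)-2-(hydroxymethyl)but-2-enoate | C=C[C@]1(C)C[C@H](OC(=O)/C(=C\C)CO)[C@H]2C(=C)C(=O)O[C@@H]2[C@H]1C(=C)CO | target

**Step count**
Total: 17 steps. Longest linear sequence: 13 steps (steps 1–10, then 15–17); the acid side chain (steps 11–14) is a four-step branch.

**Steps most likely to fail, with fallbacks**

Step 8 is at risk because C-alkylation of an aluminium allenolate by the iodomethylboronate has to compete with protonation and with loss of the alkene geometry on a hindered γ-silyloxy substrate. The fallback sets out from 12 and comes back at 15, and builds the same allylboronate by cross-coupling instead of enolate alkylation. Syn-hydrostannation of 12 (Bu3SnH, Pd(PPh3)4, THF, 0 °C) puts tin α to the ester and gives methyl (2E,4S,6S,7S)-6-ethenyl-6,8-dimethyl-2-(tributylstannyl)-4-(triethylsilyloxy)-7-[(triethylsilyloxy)methyl]nona-2,8-dienoate F1. Iododestannylation (I2, CH2Cl2, 0 °C) proceeds with retention and gives the α-iodo enoate methyl (2E,4S,6S,7S)-6-ethenyl-2-iodo-6,8-dimethyl-4-(triethylsilyloxy)-7-[(triethylsilyloxy)methyl]nona-2,8-dienoate F2. Negishi coupling of F2 with IZnCH2Bpin (from 13 and zinc dust; Pd(PPh3)4, THF, rt) then gives 15 with C8 still cis to the ester.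

Step 9 is at risk because the allylboronate must survive the Swern reagent, the 2-alkoxycarbonyl allylboronate is a weak nucleophile, and the hindered aldehyde can epimerise at C5. The fallback sets out from 11 and comes back at 18; it still forms both rings in one operation but by a radical pathway, and installs the methylene afterwards.
- Trans-hydroalumination and protonation of 11 (NaAlH2(OCH2CH2OMe)2, THF, −72 °C) gives methyl (2E,4S,6S,7S)-6-ethenyl-4-hydroxy-6,8-dimethyl-7-[(triethylsilyloxy)methyl]nona-2,8-dienoate F3.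
- TESCl and imidazole give the bis-silyl ether methyl (2E,4S,6S,7S)-6-ethenyl-6,8-dimethyl-4-(triethylsilyloxy)-7-[(triethylsilyloxy)methyl]nona-2,8-dienoate F4.
- Swern oxidation of the primary TES ether gives methyl (2E,4S,6S,7S)-6-ethenyl-7-formyl-6,8-dimethyl-4-(triethylsilyloxy)nona-2,8-dienoate F5.
- SmI2 with t-BuOH in THF (−78 to 0 °C) effects 6-exo ketyl–olefin cyclisation through the all-equatorial chair with the ketyl oxygen anti to the enoate, and the samarium alkoxide lactonises, giving (3aS,4S,6S,7S,7aR)-6-ethenyl-6-methyl-7-(prop-1-en-2-yl)-4-(triethylsilyloxy)hexahydro-1-benzofuran-2(3H)-one F6.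
- α-Methylenation: LiN(SiMe3)2 then CH2=NMe2+ I− gives the 3-[(dimethylamino)methyl] lactone F7; MeI gives its methiodide F8; NaHCO3 elimination gives 18.

Step 16 is at risk because selenium dioxide can over-oxidise to the enal or attack the C5 methine on a substrate carrying two enoates. The fallback sets out from 28 and comes back at 29, and replaces the selenium ene oxidation by ene-type chlorination and substitution. Ca(OCl)2 with solid CO2 in CH2Cl2–H2O at 0 °C gives the 2-(chloromethyl)allyl compound (3aR,4S,6S,7R,7aR)-7-(3-chloroprop-1-en-2-yl)-6-ethenyl-6-methyl-3-methylidene-2-oxooctahydro-1-benzofuran-4-yl (2Z)-2-{[(tert-butyldimethylsilyl)oxy]methyl}but-2-enoate F9. Silver-assisted hydrolysis (AgBF4, acetone–H2O, rt) passes through a 2-substituted allyl cation whose two ends are both CH2 groups, so it gives 29 without a regiochemical issue.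

**Further compounds**
F1 | step 8 | methyl (2E,4S,6S,7S)-6-ethenyl-6,8-dimethyl-2-(tributylstannyl)-4-(triethylsilyloxy)-7-[(triethylsilyloxy)methyl]nona-2,8-dienoate | C=C[C@](C)(C[C@H](O[Si](CC)(CC)CC)/C=C(/[Sn](CCCC)(CCCC)CCCC)C(=O)OC)[C@H](C(=C)C)CO[Si](CC)(CC)CC
F2 | step 8 | methyl (2E,4S,6S,7S)-6-ethenyl-2-iodo-6,8-dimethyl-4-(triethylsilyloxy)-7-[(triethylsilyloxy)methyl]nona-2,8-dienoate | C=C[C@](C)(C[C@H](O[Si](CC)(CC)CC)/C=C(/I)C(=O)OC)[C@H](C(=C)C)CO[Si](CC)(CC)CC
F3 | step 9 | methyl (2E,4S,6S,7S)-6-ethenyl-4-hydroxy-6,8-dimethyl-7-[(triethylsilyloxy)methyl]nona-2,8-dienoate | C=C[C@](C)(C[C@H](O)/C=C/C(=O)OC)[C@H](C(=C)C)CO[Si](CC)(CC)CC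
F4 | step 9 | methyl (2E,4S,6S,7S)-6-ethenyl-6,8-dimethyl-4-(triethylsilyloxy)-7-[(triethylsilyloxy)methyl]nona-2,8-dienoate | C=C[C@](C)(C[C@H](O[Si](CC)(CC)CC)/C=C/C(=O)OC)[C@H](C(=C)C)CO[Si](CC)(CC)CC
F5 | step 9 | methyl (2E,4S,6S,7S)-6-ethenyl-7-formyl-6,8-dimethyl-4-(triethylsilyloxy)nona-2,8-dienoate | C=C[C@](C)(C[C@H](O[Si](CC)(CC)CC)/C=C/C(=O)OC)[C@H](C(=C)C)C=O
F6 | step 9 | (3aS,4S,6S,7S,7aR)-6-ethenyl-6-methyl-7-(prop-1-en-2-yl)-4-(triethylsilyloxy)hexahydro-1-benzofuran-2(3H)-one | C=C[C@]1(C)C[C@H](O[Si](CC)(CC)CC)[C@H]2CC(=O)O[C@@H]2[C@H]1C(=C)C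
F7 | step 9 | 3-[(dimethylamino)methyl] derivative of F6 (C3 epimers) | C=C[C@]1(C)C[C@H](O[Si](CC)(CC)CC)[C@H]2C(CN(C)C)C(=O)O[C@@H]2[C@H]1C(=C)C
F8 | step 9 | methiodide of F7 | C=C[C@]1(C)C[C@H](O[Si](CC)(CC)CC)[C@H]2C(C[N+](C)(C)C)C(=O)O[C@@H]2[C@H]1C(=C)C.[I-]
F9 | step 16 | (3aR,4S,6S,7R,7aR)-7-(3-chloroprop-1-en-2-yl)-6-ethenyl-6-methyl-3-methylidene-2-oxooctahydro-1-benzofuran-4-yl (2Z)-2-{[(tert-butyldimethylsilyl)oxy]methyl}but-2-enoate | C=C[C@]1(C)C[C@H](OC(=O)/C(=C\C)CO[Si](C)(C)C(C)(C)C)[C@H]2C(=C)C(=O)O[C@@H]2[C@H]1C(=C)CCl
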